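## Retrosynthetic overview

1. Half 1 is the naphthalene C1'–C8a' (isoquinoline on C8'). Half 2 is the naphthalene C1''–C8a'' (isoquinoline on C1''). The two are joined C6'–C6''. The plan rests on ring A of half 2 (C1'', C2'', C3'', C4'', C4a'', C8a''). Its pattern of OMe on C4'', H on C3'', CH3 on C2'' and aryl on C1'' is what a methoxycarbene carbon (C4''), propyne (C3'', C2'') and one CO (C1'') leave behind. The CO-derived hydroxyl is a handle that no other carbon of either naphthalene has.
2. Last come hydrogenolysis of six benzyl groups and, before it, the C1''–C5 biaryl bond, made by Suzuki coupling of the C1'' triflate with an N,O-dibenzyl isoquinoline 5-boronate.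
3. Key disconnection: ring A of half 2 opens to a pentacarbonylchromium aryl(methoxy)carbene on protected half 1, propyne and CO (bonds C4''–C3'', C2''–C1'', C1''–C8a'').
4. The carbene comes from an aryl bromide, made from a C6' boronate of half 1 and benzyl 2,6-dibromophenyl ether. Halogenation of finished half 1 could not tell C6' from C1', C3' and isoquinoline C7. C6' is therefore carried as chloride from the benzaldehyde stage, while C8'–Br couples first with the same isoquinoline boronate.
5. Ring order: the hetero ring of the isoquinoline (Bischler–Napieralski; C3 from D-alaninol, C1 by trans-selective reduction), then ring A of half 1 (Stobbe condensation, acetic anhydride closure), then ring A of half 2 (Dötz).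

Key step: step 22

Assumption: the SMILES fixes only C1 and C3 of both isoquinolines (all four R, methyl groups trans in each ring) and leaves the biaryl axes open, so the two hindered isoquinoline–naphthalene axes are formed without control and atropisomers are separated by chromatography where wanted.

Shorthand: H1 = 1-(benzyloxy)-4-[(1R,3R)-2-benzyl-8-(benzyloxy)-1,3-dimethyl-1,2,3,4-tetrahydroisoquinolin-5-yl]-8-methoxy-6-methylnaphthalen-2-yl, which is protected half 1 bound through C6'.

## Isoquinoline boronate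

Step 1
Reactants: 1 tert-butyl [(2R)-1-hydroxypropan-2-yl]carbamate (N-Boc-D-alaninol, the commercial carbamate of D-alaninol)
Product: 3 tert-butyl (4R)-4-methyl-1,2,3-oxathiazolidine-3-carboxylate 2,2-dioxide, via sulfamidite 2 (not isolated)
Conditions: SOCl2, pyridine, MeCN, −40 °C to rt; then RuCl3 (cat.), NaIO4, MeCN/H2O, 0 °C
Reagents that add atoms: thionyl chloride O=S(Cl)Cl; sodium periodate [Na+].[O-]I(=O)(=O)=O
Why: Cyclic sulfamidate synthesis: SOCl2 ties N–H and O–H into the five-membered sulfamidite and RuO4 generated from RuCl3/NaIO4 oxidises sulfur, and neither event touches the C–N stereocentre, which stays R.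

Step 2
Reactants: 4 1-(benzyloxy)-3-bromobenzene; 3 cyclic sulfamidate
Product: 7 tert-butyl {(2R)-1-[3-(benzyloxy)phenyl]propan-2-yl}carbamate, via Grignard reagent 5 (not isolated), via N-sulfamate salt 6 (not isolated)
Conditions: Mg, THF, reflux; then 3, CuI (cat.), THF, −20 °C to rt; then 10% aq citric acid, rt
Reagents that add atoms: none
Why: Copper-catalysed SN2 opening of a cyclic sulfamidate by an aryl Grignard reagent occurs at the primary C–O carbon, so the purchased stereocentre is untouched and becomes C3 (R), and mild acid then hydrolyses the N-sulfate while the Boc group stays.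

Step 3
Reactants: 7 Boc-amine
Product: 8 tert-butyl {(2R)-1-[5-(benzyloxy)-2-bromophenyl]propan-2-yl}carbamate
Conditions: NBS, MeCN, 0 °C to rt, dark
Reagents that add atoms: N-bromosuccinimide O=C1CCC(=O)N1Br
Why: Electrophilic aromatic bromination with NBS in MeCN goes para to the ether oxygen of 3-alkyl aryl ethers, which puts bromine on the future C5, where it first blocks the wrong ring closure and later serves as the coupling handle.

Step 4
Reactants: 8 bromo carbamate
Product: 10 N-{(2R)-1-[5-(benzyloxy)-2-bromophenyl]propan-2-yl}acetamide, via amine hydrochloride 9 (not isolated)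
Conditions: 4 M HCl in dioxane, rt; evaporate; Ac2O, Et3N, CH2Cl2, 0 °C to rt
Reagents that add atoms: acetic anhydride CC(=O)OC(C)=O
Why: Acidolysis of the Boc group followed by N-acetylation brings in C1 and its methyl group without touching the stereocentre or the aryl benzyl ether.

Step 5
Reactants: 10 acetamide
Product: 11 (3R)-8-(benzyloxy)-5-bromo-1,3-dimethyl-3,4-dihydroisoquinoline
Conditions: Tf2O, 2-chloropyridine, CH2Cl2, −78 °C to 40 °C
Reagents that add atoms: none
Why: In this Bischler–Napieralski cyclodehydration the nitrilium ion can attack only the free carbon ortho to the side chain, which is activated by the adjacent benzyloxy group, because the other ortho carbon (para to oxygen) carries bromine.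

Step 6
Reactants: 11 dihydroisoquinoline
Product: 12 (1R,3R)-8-(benzyloxy)-5-bromo-1,3-dimethyl-1,2,3,4-tetrahydroisoquinoline
Conditions: AlMe3, LiAlH4, THF, −78 °C to 0 °C
Reagents that add atoms: none
Why: In this Lewis acid-assisted cyclic imine reduction, AlMe3 on nitrogen drives the C3 methyl pseudoaxial through allylic-type strain, and the stereoelectronically preferred pseudoaxial hydride delivery to C1 leaves the C1 methyl pseudoequatorial, trans to C3 (1R); the aryl bromide is inert at this temperature.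

Step 7
Reactants: 12 secondary amine
Product: 13 (1R,3R)-2-benzyl-8-(benzyloxy)-5-bromo-1,3-dimethyl-1,2,3,4-tetrahydroisoquinoline
Conditions: BnBr, K2CO3, MeCN, 60 °C
Reagents that add atoms: benzyl bromide BrCc1ccccc1
Why: SN2 N-alkylation stops at the tertiary amine because nitrogen is flanked by two branched carbons, and neither stereocentre is acidic under carbonate.

Step 8
Reactants: 13 aryl bromide
Product: 14 (1R,3R)-2-benzyl-8-(benzyloxy)-1,3-dimethyl-5-(4,4,5,5-tetramethyl-1,3,2-dioxaborolan-2-yl)-1,2,3,4-tetrahydroisoquinoline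
Conditions: B2pin2, Pd(dppf)Cl2 (cat.), KOAc, dioxane, 90 °C
Reagents that add atoms: bis(pinacolato)diboron CC1(C)OB(OC1(C)C)B1OC(C)(C)C(C)(C)O1
Why: Miyaura borylation of an aryl bromide, in which the weak base KOAc keeps the new boronate from coupling with unreacted bromide and both the benzyl groups and the amine are tolerated.

## Naphthalene of half 1

Step 9
Reactants: 15 2-bromo-5-hydroxybenzaldehyde
Product: 16 2-bromo-4-chloro-5-hydroxybenzaldehyde
Conditions: NCS, TFA (cat.), MeCN, 50 °C
Reagents that add atoms: N-chlorosuccinimide O=C1CCC(=O)N1Cl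
Why: In this electrophilic aromatic chlorination the position para to the hydroxyl carries bromine and C6 is wedged between OH and CHO, so chlorine enters at C4, as the second halogen does in the known dihalogenation of 3-hydroxybenzaldehyde.

Step 10
Reactants: 16 chlorophenol
Product: 17 5-(benzyloxy)-2-bromo-4-chlorobenzaldehyde
Conditions: BnBr, K2CO3, DMF, rt
Reagents that add atoms: benzyl bromide BrCc1ccccc1
Why: Williamson ether synthesis on an acidic phenol, with the aldehyde and both halogens inert.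

Step 11
Reactants: 17 aldehyde; 18 diethyl succinate
Product: 19 (3E)-4-[5-(benzyloxy)-2-bromo-4-chlorophenyl]-3-(ethoxycarbonyl)but-3-enoic acid
Conditions: KOtBu, t-BuOH, 50 °C; then aq HCl
Reagents that add atoms: none
Why: In the Stobbe condensation the succinate enolate adds to the aldehyde, the alkoxide lactonises, and base-induced opening of the lactone gives the E half-ester, whose aryl group lies cis to CH2CO2H as the ring closure requires.

Step 12
Reactants: 19 half-ester
Product: 20 ethyl 4-acetoxy-5-(benzyloxy)-8-bromo-6-chloronaphthalene-2-carboxylate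
Conditions: Ac2O, NaOAc, reflux
Reagents that add atoms: acetic anhydride CC(=O)OC(C)=O
Why: Ring A of half 1 closes by intramolecular acylation through the mixed anhydride (or the ketene derived from it) at the only free carbon ortho to the side chain, the other one bearing bromine, and the naphthol formed is trapped as its acetate.

Step 13
Reactants: 20 naphthyl acetate
Product: 22 ethyl 5-(benzyloxy)-8-bromo-6-chloro-4-methoxynaphthalene-2-carboxylate, via free naphthol 21 (not isolated)
Conditions: K2CO3, EtOH, rt; evaporate; MeI, K2CO3, acetone, reflux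
Reagents that add atoms: iodomethane CI
Why: Base-mediated ethanolysis of the aryl acetate (ethanol avoids scrambling of the ethyl ester) followed by Williamson methylation sets the C4' methoxy group apart from the C5' benzyl ether.

Step 14
Reactants: 22 ester
Product: 23 [5-(benzyloxy)-8-bromo-6-chloro-4-methoxynaphthalen-2-yl]methanol
Conditions: LiAlH4, THF, 0 °C
Reagents that add atoms: none
Why: Hydride reduction of the ester is fast at 0 °C, where the aryl bromide, aryl chloride and benzyl ether are not attacked.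

Step 15
Reactants: 23 benzylic alcohol
Product: 25 1-(benzyloxy)-4-bromo-2-chloro-8-methoxy-6-methylnaphthalene, via mesylate 24 (not isolated)
Conditions: MsCl, Et3N, THF, 0 °C; then LiEt3BH, 0 °C to rt
Reagents that add atoms: none
Why: The benzylic alcohol is deoxygenated by mesylation and SN2 hydride displacement with LiEt3BH, which is far faster than any reduction of the aryl halides.

## Assembly

Step 16
Reactants: 25 bromochloronaphthalene; 14 isoquinoline boronate
Product: 26 (1R,3R)-2-benzyl-8-(benzyloxy)-5-[4-(benzyloxy)-3-chloro-5-methoxy-7-methylnaphthalen-1-yl]-1,3-dimethyl-1,2,3,4-tetrahydroisoquinoline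
Conditions: Pd(PPh3)4 (cat.), K3PO4, DME/H2O, 85 °C
Reagents that add atoms: none
Why: In this Suzuki–Miyaura coupling Pd(PPh3)4 inserts into the C8'–Br bond but not into the electron-rich, flanked C6'–Cl bond, so only the C8'–C5 axis is formed.

Step 17
Reactants: 26 aryl chloride
Product: 27 (1R,3R)-2-benzyl-8-(benzyloxy)-5-[4-(benzyloxy)-5-methoxy-7-methyl-3-(4,4,5,5-tetramethyl-1,3,2-dioxaborolan-2-yl)naphthalen-1-yl]-1,3-dimethyl-1,2,3,4-tetrahydroisoquinoline
Conditions: B2pin2, Pd2(dba)3 (cat.), XPhos, KOAc, dioxane, 110 °C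
Reagents that add atoms: bis(pinacolato)diboron CC1(C)OB(OC1(C)C)B1OC(C)(C)C(C)(C)O1
Why: Miyaura borylation of an aryl chloride, in which the bulky electron-rich biaryl phosphine makes oxidative addition into electron-rich ortho-alkoxy C–Cl bonds possible.

Step 18
Reactants: 28 2,6-dibromophenol
Product: 29 2-(benzyloxy)-1,3-dibromobenzene
Conditions: BnBr, K2CO3, DMF, rt
Reagents that add atoms: benzyl bromide BrCc1ccccc1
Why: Williamson ether synthesis on an acidic, only moderately hindered phenol.

Step 19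
Reactants: 27 C6' boronate; 29 dibromide
Product: 30 2-(benzyloxy)-1-bromo-3-(H1)benzene
Conditions: 29 (3 equiv), Pd(PPh3)4 (cat.), K3PO4, DME/H2O, 85 °C
Reagents that add atoms: none
Why: In this Suzuki–Miyaura coupling the two C–Br bonds of 29 are equivalent, so a threefold excess of this cheap partner holds the reaction at mono-coupling, and the surplus ether is recovered.

Step 20
Reactants: 30 aryl bromide; 31 chromium hexacarbonyl
Product: 34 tetramethylammonium pentacarbonyl{[2-(benzyloxy)-3-(H1)phenyl]oxidocarbene}chromate, via aryllithium 32 (not isolated), via lithium acylchromate 33 (not isolated)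
Conditions: n-BuLi, THF, −78 °C; Cr(CO)6, −78 °C to rt; then Me4NBr, degassed H2O/CH2Cl2
Reagents that add atoms: tetramethylammonium bromide C[N+](C)(C)C.[Br-]
Why: This is the first half of the Fischer carbene synthesis: bromine–lithium exchange outruns any deprotonation at −78 °C, the aryllithium adds to a CO ligand, and cation metathesis gives the storable ammonium acylate.

Step 21
Reactants: 34 ammonium acylchromate
Product: 36 pentacarbonyl{[2-(benzyloxy)-3-(H1)phenyl](methoxy)carbene}chromium, via acetoxycarbene complex 35 (not isolated)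
Conditions: AcBr, CH2Cl2, −40 °C; then MeOH, −40 °C to 0 °C
Reagents that add atoms: methanol CO
Why: O-acylation of the acylate followed by addition–elimination of methanol at the carbene carbon is the established acyloxycarbene route to alkoxycarbenes, and it avoids oxonium salts or MeOTf, which could quaternise the N-benzyl amine.

Step 22
Reactants: 36 carbene complex; 37 propyne
Product: 39 5-(benzyloxy)-4-methoxy-2-methyl-6-(H1)naphthalen-1-ol, via Cr(CO)3 naphthol complex 38 (not isolated)
Conditions: propyne (3 equiv), THF, sealed tube, 55 °C, argon; then air, Et2O, rt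
Reagents that add atoms: none
Why: This is a Dötz benzannulation, known for ortho-alkoxyaryl(methoxy)carbene pentacarbonylchromium complexes and terminal alkynes, which give 5-alkoxy-4-methoxy-1-naphthols. Heat expels one cis CO (the neighbouring benzyloxy oxygen can hold the free site for a time), propyne binds and inserts into the Cr=C bond (C4''–C3''), and CO insertion into the new vinylcarbene gives the chromium-bound vinylketene (C2''–C1''). Ring A of half 2, six-membered and all-carbon, then closes by a six-electron electrocyclisation of the aryl vinylketene (C1''–C8a''), and enolisation gives naphthol complex 38, from which air removes Cr(CO)3. The site of closure needs no control because the second carbon ortho to the carbene carbon carries the benzyloxy group, and the alkyne orientation is set by size: the methyl-bearing carbon keeps away from the carbene substituents and ends next to the CO-derived C1'', the CH next to C4''. Naphthol formation has to win over the indene pathway without CO insertion, which chromium, a methoxycarbene, THF and a terminal alkyne all favour. No stereocentre is made, the two existing ones lie far from the reacting atoms, and the hindered tertiary amine cannot aminolyse the carbene as an N–H amine would.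

Step 23
Reactants: 39 naphthol
Product: 40 5-(benzyloxy)-4-methoxy-2-methyl-6-(H1)naphthalen-1-yl trifluoromethanesulfonate
Conditions: PhNTf2, Cs2CO3, DMF, 0 °C to rt, argon
Reagents that add atoms: N-phenylbis(trifluoromethanesulfonimide) O=S(=O)(N(c1ccccc1)S(=O)(=O)C(F)(F)F)C(F)(F)F
Why: O-sulfonylation of the naphthoxide with the mild triflyl donor PhNTf2 spares the tertiary amine that Tf2O would attack, and it also protects the oxidation-prone 4-methoxy-1-naphthol.

Step 24
Reactants: 40 triflate; 14 isoquinoline boronate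
Product: 41 (1R,3R)-2-benzyl-8-(benzyloxy)-5-[5-(benzyloxy)-4-methoxy-2-methyl-6-(H1)naphthalen-1-yl]-1,3-dimethyl-1,2,3,4-tetrahydroisoquinoline
Conditions: Pd(OAc)2 (cat.), SPhos, K3PO4, toluene/H2O, 100 °C
Reagents that add atoms: none
Why: Suzuki–Miyaura coupling of an aryl triflate, where SPhos is the ligand type proven for biaryls with three ortho substituents, here C2''–CH3, the C8a'' ring fusion and the isoquinoline C4a.

Step 25
Reactants: 41 hexabenzyl dimer
Product: 42 CNP0077060.1
Conditions: H2 (1 atm), 10% Pd/C, MeOH/THF, rt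
Reagents that add atoms: none
Why: Catalytic hydrogenolysis cleaves the four aryl benzyl ethers and the two N-benzyl groups in one operation, while the methyl ethers, the naphthalenes and the four stereocentres (whose ring C1–N bonds are much more hindered) remain.

## Compound list

1 | tert-butyl [(2R)-1-hydroxypropan-2-yl]carbamate (N-Boc-D-alaninol) | C[C@@H](NC(=O)OC(C)(C)C)CO | starting material
2 | tert-butyl (4R)-4-methyl-1,2,3-oxathiazolidine-3-carboxylate 2-oxide | C[C@@H]1COS(=O)N1C(=O)OC(C)(C)C | intermediate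
3 | tert-butyl (4R)-4-methyl-1,2,3-oxathiazolidine-3-carboxylate 2,2-dioxide | C[C@@H]1COS(=O)(=O)N1C(=O)OC(C)(C)C | intermediate
4 | 1-(benzyloxy)-3-bromobenzene | Brc1cccc(OCc2ccccc2)c1 | starting material
5 | [3-(benzyloxy)phenyl]magnesium bromide | Br[Mg]c1cccc(OCc2ccccc2)c1 | intermediate
6 | bromomagnesium N-Boc-N-{(2R)-1-[3-(benzyloxy)phenyl]propan-2-yl}sulfamate | C[C@@H](N(C(=O)OC(C)(C)C)S(=O)(=O)[O-])Cc1cccc(OCc2ccccc2)c1.[Mg+2].[Br-] | intermediate
7 | tert-butyl {(2R)-1-[3-(benzyloxy)phenyl]propan-2-yl}carbamate | C[C@@H](NC(=O)OC(C)(C)C)Cc1cccc(OCc2ccccc2)c1 | intermediate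
8 | tert-butyl {(2R)-1-[5-(benzyloxy)-2-bromophenyl]propan-2-yl}carbamate | C[C@@H](NC(=O)OC(C)(C)C)Cc1cc(OCc2ccccc2)ccc1Br | intermediate
9 | (2R)-1-[5-(benzyloxy)-2-bromophenyl]propan-2-amine hydrochloride | C[C@@H](N)Cc1cc(OCc2ccccc2)ccc1Br.Cl | intermediate
10 | N-{(2R)-1-[5-(benzyloxy)-2-bromophenyl]propan-2-yl}acetamide | C[C@@H](NC(C)=O)Cc1cc(OCc2ccccc2)ccc1Br | intermediate
11 | (3R)-8-(benzyloxy)-5-bromo-1,3-dimethyl-3,4-dihydroisoquinoline | C[C@@H]1Cc2c(Br)ccc(OCc3ccccc3)c2C(C)=N1 | intermediate
12 | (1R,3R)-8-(benzyloxy)-5-bromo-1,3-dimethyl-1,2,3,4-tetrahydroisoquinoline | Brc1ccc(OCc2ccccc2)c2c1C[C@@H](C)N[C@@H]2C | intermediate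
13 | (1R,3R)-2-benzyl-8-(benzyloxy)-5-bromo-1,3-dimethyl-1,2,3,4-tetrahydroisoquinoline | Brc1ccc(OCc2ccccc2)c2c1C[C@@H](C)N(Cc1ccccc1)[C@@H]2C | intermediate
14 | (1R,3R)-2-benzyl-8-(benzyloxy)-1,3-dimethyl-5-(4,4,5,5-tetramethyl-1,3,2-dioxaborolan-2-yl)-1,2,3,4-tetrahydroisoquinoline | CC1(C)OB(OC1(C)C)c1ccc(OCc2ccccc2)c2c1C[C@@H](C)N(Cc1ccccc1)[C@@H]2C | intermediate
15 | 2-bromo-5-hydroxybenzaldehyde | O=Cc1cc(O)ccc1Br | starting material
16 | 2-bromo-4-chloro-5-hydroxybenzaldehyde | O=Cc1cc(O)c(Cl)cc1Br | intermediate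
17 | 5-(benzyloxy)-2-bromo-4-chlorobenzaldehyde | O=Cc1cc(OCc2ccccc2)c(Cl)cc1Br | intermediate
18 | diethyl succinate | CCOC(=O)CCC(=O)OCC | starting material
19 | (3E)-4-[5-(benzyloxy)-2-bromo-4-chlorophenyl]-3-(ethoxycarbonyl)but-3-enoic acid | CCOC(=O)/C(CC(=O)O)=C/c1cc(OCc2ccccc2)c(Cl)cc1Br | intermediate
20 | ethyl 4-acetoxy-5-(benzyloxy)-8-bromo-6-chloronaphthalene-2-carboxylate | CCOC(=O)c1cc(OC(C)=O)c2c(OCc3ccccc3)c(Cl)cc(Br)c2c1 | intermediate
21 | ethyl 5-(benzyloxy)-8-bromo-6-chloro-4-hydroxynaphthalene-2-carboxylate | CCOC(=O)c1cc(O)c2c(OCc3ccccc3)c(Cl)cc(Br)c2c1 | intermediate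
22 | ethyl 5-(benzyloxy)-8-bromo-6-chloro-4-methoxynaphthalene-2-carboxylate | CCOC(=O)c1cc(OC)c2c(OCc3ccccc3)c(Cl)cc(Br)c2c1 | intermediate
23 | [5-(benzyloxy)-8-bromo-6-chloro-4-methoxynaphthalen-2-yl]methanol | OCc1cc(OC)c2c(OCc3ccccc3)c(Cl)cc(Br)c2c1 | intermediate
24 | [5-(benzyloxy)-8-bromo-6-chloro-4-methoxynaphthalen-2-yl]methyl methanesulfonate | CS(=O)(=O)OCc1cc(OC)c2c(OCc3ccccc3)c(Cl)cc(Br)c2c1 | intermediate
25 | 1-(benzyloxy)-4-bromo-2-chloro-8-methoxy-6-methylnaphthalene | COc1cc(C)cc2c(Br)cc(Cl)c(OCc3ccccc3)c12 | intermediate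
26 | protected half 1 with C6' chloride | COc1cc(C)cc2c(-c3ccc(OCc4ccccc4)c4c3C[C@@H](C)N(Cc3ccccc3)[C@@H]4C)cc(Cl)c(OCc3ccccc3)c12 | intermediate
27 | protected half 1 with C6' pinacol boronate | COc1cc(C)cc2c(-c3ccc(OCc4ccccc4)c4c3C[C@@H](C)N(Cc3ccccc3)[C@@H]4C)cc(B3OC(C)(C)C(C)(C)O3)c(OCc3ccccc3)c12 | intermediate
28 | 2,6-dibromophenol | Oc1c(Br)cccc1Br | starting material
29 | 2-(benzyloxy)-1,3-dibromobenzene | Brc1cccc(Br)c1OCc1ccccc1 | intermediate
30 | 2-(benzyloxy)-1-bromo-3-(H1)benzene | Brc1cccc(-c2cc(-c3ccc(OCc5ccccc5)c4c3C[C@@H](C)N(Cc3ccccc3)[C@@H]4C)c3cc(C)cc(OC)c3c2OCc2ccccc2)c1OCc1ccccc1 | intermediate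
31 | chromium hexacarbonyl | O=C=[Cr](=C=O)(=C=O)(=C=O)(=C=O)=C=O | starting material
32 | [2-(benzyloxy)-3-(H1)phenyl]lithium | [Li]c1cccc(-c2cc(-c3ccc(OCc5ccccc5)c4c3C[C@@H](C)N(Cc3ccccc3)[C@@H]4C)c3cc(C)cc(OC)c3c2OCc2ccccc2)c1OCc1ccccc1 | intermediate
33 | lithium pentacarbonyl{[2-(benzyloxy)-3-(H1)phenyl]oxidocarbene}chromate | [Li+].[O-]C(=[Cr](=C=O)(=C=O)(=C=O)(=C=O)=C=O)c1cccc(-c2cc(-c3ccc(OCc5ccccc5)c4c3C[C@@H](C)N(Cc3ccccc3)[C@@H]4C)c3cc(C)cc(OC)c3c2OCc2ccccc2)c1OCc1ccccc1 | intermediate
34 | tetramethylammonium pentacarbonyl{[2-(benzyloxy)-3-(H1)phenyl]oxidocarbene}chromate | C[N+](C)(C)C.[O-]C(=[Cr](=C=O)(=C=O)(=C=O)(=C=O)=C=O)c1cccc(-c2cc(-c3ccc(OCc5ccccc5)c4c3C[C@@H](C)N(Cc3ccccc3)[C@@H]4C)c3cc(C)cc(OC)c3c2OCc2ccccc2)c1OCc1ccccc1 | intermediate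
35 | pentacarbonyl{acetoxy[2-(benzyloxy)-3-(H1)phenyl]carbene}chromium | CC(=O)OC(=[Cr](=C=O)(=C=O)(=C=O)(=C=O)=C=O)c1cccc(-c2cc(-c3ccc(OCc5ccccc5)c4c3C[C@@H](C)N(Cc3ccccc3)[C@@H]4C)c3cc(C)cc(OC)c3c2OCc2ccccc2)c1OCc1ccccc1 | intermediate
36 | pentacarbonyl{[2-(benzyloxy)-3-(H1)phenyl](methoxy)carbene}chromium | COC(=[Cr](=C=O)(=C=O)(=C=O)(=C=O)=C=O)c1cccc(-c2cc(-c3ccc(OCc5ccccc5)c4c3C[C@@H](C)N(Cc3ccccc3)[C@@H]4C)c3cc(C)cc(OC)c3c2OCc2ccccc2)c1OCc1ccccc1 | intermediate
37 | propyne | CC#C | starting material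
38 | tricarbonylchromium η6 complex of 39 (haptic bond not drawn) | COc1cc(C)c(O)c2ccc(-c3cc(-c4ccc(OCc6ccccc6)c5c4C[C@@H](C)N(Cc4ccccc4)[C@@H]5C)c4cc(C)cc(OC)c4c3OCc3ccccc3)c(OCc3ccccc3)c12.O=C=[Cr](=C=O)=C=O | intermediate
39 | 5-(benzyloxy)-4-methoxy-2-methyl-6-(H1)naphthalen-1-ol | COc1cc(C)c(O)c2ccc(-c3cc(-c4ccc(OCc6ccccc6)c5c4C[C@@H](C)N(Cc4ccccc4)[C@@H]5C)c4cc(C)cc(OC)c4c3OCc3ccccc3)c(OCc3ccccc3)c12 | intermediate
40 | 5-(benzyloxy)-4-methoxy-2-methyl-6-(H1)naphthalen-1-yl trifluoromethanesulfonate | COc1cc(C)c(OS(=O)(=O)C(F)(F)F)c2ccc(-c3cc(-c4ccc(OCc6ccccc6)c5c4C[C@@H](C)N(Cc4ccccc4)[C@@H]5C)c4cc(C)cc(OC)c4c3OCc3ccccc3)c(OCc3ccccc3)c12 | intermediate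
41 | hexabenzyl-protected dimer | COc1cc(C)c(-c3ccc(OCc4ccccc4)c4c3C[C@@H](C)N(Cc3ccccc3)[C@@H]4C)c2ccc(-c3cc(-c4ccc(OCc6ccccc6)c5c4C[C@@H](C)N(Cc4ccccc4)[C@@H]5C)c4cc(C)cc(OC)c4c3OCc3ccccc3)c(OCc3ccccc3)c12 | intermediate
42 | CNP0077060.1 | COc1cc(C)cc2c(-c3ccc(O)c4c3C[C@@H](C)N[C@@H]4C)cc(-c3ccc4c(-c5ccc(O)c6c5C[C@@H](C)N[C@@H]6C)c(C)cc(OC)c4c3O)c(O)c12 | target

## Step count and risks

Total step count: 25.
Longest linear sequence: 17 steps (steps 1–8, 16, 17, 19–25).

**Step 22.**
- **What may go wrong:** After propyne insertion the vinylcarbene may cyclise without taking up CO (the indene pathway). The crowded complex may decay before it loses CO. The electron-rich naphthol may be over-oxidised while chromium is stripped in air.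
- **Fallback:** The ring construction is moved to a small, amine-free arene and the halves are joined afterwards.
  - It sets out from 29. Exchange of one bromine with n-BuLi, addition to Cr(CO)6 and methylation with Me3OBF4 should give pentacarbonyl{[2-(benzyloxy)-3-bromophenyl](methoxy)carbene}chromium F1.
  - Heating F1 with propyne in THF and removing chromium in air should give 5-(benzyloxy)-6-bromo-4-methoxy-2-methylnaphthalen-1-ol F2.
  - PhNTf2/Cs2CO3 converts F2 into 5-(benzyloxy)-6-bromo-4-methoxy-2-methylnaphthalen-1-yl trifluoromethanesulfonate F3.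
  - Suzuki coupling of F3 with boronate 27 under Pd(PPh3)4, which prefers the C–Br bond to the flanked C1 triflate, comes back to the route at 40.

**Step 24.**
- **What may go wrong:** Transmetalation of the hindered pinacol boronate at the flanked arylpalladium centre may be slow. That would leave time for S–O cleavage of the triflate by aqueous base and for protodeboronation.
- **Fallback:** The boron nucleophile and the aqueous base are given up for an anhydrous Negishi coupling.
  - It sets out from 13. Bromine–lithium exchange with n-BuLi at −78 °C and ZnCl2 give [(1R,3R)-2-benzyl-8-(benzyloxy)-1,3-dimethyl-1,2,3,4-tetrahydroisoquinolin-5-yl]zinc chloride F4.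
  - F4 is coupled with triflate 40 using Pd2(dba)3/RuPhos in THF at 65 °C and comes back to the route at 41.

**Step 20.**
- **What may go wrong:** Poorly soluble Cr(CO)6 is slow to react. In that time the aryllithium may take a proton from the neighbouring benzylic OCH2 group, with Wittig rearrangement following, or from the medium.
- **Fallback:** The polarity is reversed, with a nucleophilic chromium reagent and an acyl electrophile.
  - It sets out from 27. Commercial methyl 3-bromo-2-hydroxybenzoate is benzylated (BnBr, K2CO3) to methyl 2-(benzyloxy)-3-bromobenzoate F5.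
  - Suzuki coupling of F5 with 27 (Pd(PPh3)4, K3PO4) gives methyl 2-(benzyloxy)-3-(H1)benzoate F6.
  - LiOH in THF/H2O gives 2-(benzyloxy)-3-(H1)benzoic acid F7.
  - 1-Chloro-N,N,2-trimethylpropenylamine under neutral conditions gives 2-(benzyloxy)-3-(H1)benzoyl chloride F8.
  - K2Cr(CO)5 (from Cr(CO)6 and C8K in THF at −78 °C) is acylated by F8, and cation exchange with Me4NBr comes back to the route at 34.

Further compounds

F1 | step 22 | pentacarbonyl{[2-(benzyloxy)-3-bromophenyl](methoxy)carbene}chromium | COC(=[Cr](=C=O)(=C=O)(=C=O)(=C=O)=C=O)c1cccc(Br)c1OCc1ccccc1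
F2 | step 22 | 5-(benzyloxy)-6-bromo-4-methoxy-2-methylnaphthalen-1-ol | COc1cc(C)c(O)c2ccc(Br)c(OCc3ccccc3)c12
F3 | step 22 | 5-(benzyloxy)-6-bromo-4-methoxy-2-methylnaphthalen-1-yl trifluoromethanesulfonate | COc1cc(C)c(OS(=O)(=O)C(F)(F)F)c2ccc(Br)c(OCc3ccccc3)c12
F4 | step 24 | [(1R,3R)-2-benzyl-8-(benzyloxy)-1,3-dimethyl-1,2,3,4-tetrahydroisoquinolin-5-yl]zinc chloride | Cl[Zn]c1ccc(OCc2ccccc2)c2c1C[C@@H](C)N(Cc1ccccc1)[C@@H]2C
F5 | step 20 | methyl 2-(benzyloxy)-3-bromobenzoate | COC(=O)c1cccc(Br)c1OCc1ccccc1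
F6 | step 20 | methyl 2-(benzyloxy)-3-(H1)benzoate | COC(=O)c1cccc(-c2cc(-c3ccc(OCc5ccccc5)c4c3C[C@@H](C)N(Cc3ccccc3)[C@@H]4C)c3cc(C)cc(OC)c3c2OCc2ccccc2)c1OCc1ccccc1
F7 | step 20 | 2-(benzyloxy)-3-(H1)benzoic acid | OC(=O)c1cccc(-c2cc(-c3ccc(OCc5ccccc5)c4c3C[C@@H](C)N(Cc3ccccc3)[C@@H]4C)c3cc(C)cc(OC)c3c2OCc2ccccc2)c1OCc1ccccc1
F8 | step 20 | 2-(benzyloxy)-3-(H1)benzoyl chloride | ClC(=O)c1cccc(-c2cc(-c3ccc(OCc5ccccc5)c4c3C[C@@H](C)N(Cc3ccccc3)[C@@H]4C)c3cc(C)cc(OC)c3c2OCc2ccccc2)c1OCc1ccccc1
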